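The flavanone is disconnected at C2–C3 and at O1–C8a, so that ring C becomes the product of a formal [4+2] annulation between 4-(methoxymethoxy)benzaldehyde and the enol silane of a 2-fluoroacetophenone that already carries all of ring A. In one flask a catalytic enantioselective Mukaiyama aldol sets C2 and a fluoride-relayed SNAr closes ring C, Me3SiF being the only by-product. The step exploits that C8a is ortho to the C4 carbonyl through C4a: a fluorine there is activated by the ketone whose enol is the aldol donor, and fluorine at C8a versus oxygen at C5 fixes the 6-methyl/8-prenyl pattern. The precursor is made by three directed lithiations of 5-fluororesorcinol bis-MOM ether.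

Key step: step 6

Assumption: the oxazaborolidinone derived from (S)-tryptophan is taken to direct the enol silane to the Re face of aromatic aldehydes, so the (R)-tryptophan-derived catalyst is specified for the Si-face attack that gives the 2S product; if the sense proves opposite, the enantiomeric catalyst is used.

Step 1
Reactants: 1 5-fluorobenzene-1,3-diol
Product: 2 1-fluoro-3,5-bis(methoxymethoxy)benzene
Conditions: MOMCl, i-Pr2NEt, CH2Cl2, 0 °C → rt
Reagents that add atoms: chloromethyl methyl ether (MOMCl), COCCl
Why: O-alkylation of both phenols by the reactive α-chloro ether under amine base (MOM protection) should give the bis-acetal, which serves later as base-stable protection and as a directing group for metalation.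

Step 2
Reactants: 2 1-fluoro-3,5-bis(methoxymethoxy)benzene
Product: 4 5-fluoro-1,3-bis(methoxymethoxy)-2-methylbenzene, via aryllithium 3 (not isolated)
Conditions: n-BuLi, Et2O, −30 °C; then MeI, −78 °C → rt
Reagents that add atoms: iodomethane, CI
Why: Directed ortho-metalation under coordination control should remove the C–H flanked by both OMOM groups (chelation by two acetal oxygens), and the aryllithium is then methylated by SN2 on MeI.

Step 3
Reactants: 4 5-fluoro-1,3-bis(methoxymethoxy)-2-methylbenzene
Product: 6 1-fluoro-3,5-bis(methoxymethoxy)-4-methyl-2-(3-methylbut-2-en-1-yl)benzene, via aryllithium 5 (not isolated)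
Conditions: s-BuLi, THF, −78 °C; then CuBr·SMe2 (20 mol %), prenyl bromide, −78 → −50 °C
Reagents that add atoms: prenyl bromide (1-bromo-3-methylbut-2-ene), CC(C)=CCBr
Why: Directed ortho-metalation at one of the two equivalent remaining ring positions (each acidified by ortho F and ortho OMOM, and kept at −78 °C so that LiF is not lost) is followed by copper-catalysed allylic substitution at the primary carbon of prenyl bromide.

Step 4
Reactants: 6 1-fluoro-3,5-bis(methoxymethoxy)-4-methyl-2-(3-methylbut-2-en-1-yl)benzene
Product: 8 1-[2-fluoro-4,6-bis(methoxymethoxy)-5-methyl-3-(3-methylbut-2-en-1-yl)phenyl]ethan-1-one, via aryllithium 7 (not isolated)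
Conditions: s-BuLi, THF, −78 °C; then MeC(O)N(OMe)Me, −78 → −20 °C; then H2O
Reagents that add atoms: N-methoxy-N-methylacetamide, CC(=O)N(C)OC
Why: Directed ortho-metalation of the last ring C–H (flanked by F and OMOM, kinetically far more acidic than the benzylic–allylic CH2) and Weinreb ketone synthesis should stop cleanly at the methyl ketone after work-up.

Step 5
Reactants: 8 1-[2-fluoro-4,6-bis(methoxymethoxy)-5-methyl-3-(3-methylbut-2-en-1-yl)phenyl]ethan-1-one
Product: 10 {1-[2-fluoro-4,6-bis(methoxymethoxy)-5-methyl-3-(3-methylbut-2-en-1-yl)phenyl]ethenyloxy}trimethylsilane, via lithium enolate 9 (not isolated)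
Conditions: LiN(i-Pr)2, THF, −78 °C; then Me3SiCl, −78 → 0 °C; non-aqueous work-up (pentane, filtration), used crude
Reagents that add atoms: chlorotrimethylsilane, C[Si](C)(C)Cl
Why: Kinetic enolisation of the only enolisable position and O-silylation of the lithium enolate (silyl enol ether formation) should proceed without touching the aryl fluoride or the MOM groups.

Step 6
Reactants: 10 {1-[2-fluoro-4,6-bis(methoxymethoxy)-5-methyl-3-(3-methylbut-2-en-1-yl)phenyl]ethenyloxy}trimethylsilane; 11 4-(methoxymethoxy)benzaldehyde (slight excess)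
Product: 14 (2S)-5,7-bis(methoxymethoxy)-2-[4-(methoxymethoxy)phenyl]-6-methyl-8-(3-methylbut-2-en-1-yl)-2,3-dihydro-4H-chromen-4-one, via silyl aldol 12 (not isolated), via alkoxide 13 (not isolated)
Conditions: (4R)-2-butyl-4-(1H-indol-3-ylmethyl)-3-tosyl-1,3,2-oxazaborolidin-5-one (20 mol %), EtCN, −78 °C; then Bu4N[Ph3SiF2] (40 mol %), THF, −78 → −20 °C; pH 7 buffer quench
Reagents that add atoms: none
Why: Proposed new method: the chiral boron Lewis acid binds aldehyde 11 and enol silane 10 adds through its CH2 terminus to the Si face with silyl transfer (catalytic enantioselective Mukaiyama aldol, bond C2–C3) to give 12, after which fluoride cleaves the O–Si bond and alkoxide 13 attacks C8a of ring A and expels the fluoride that continues the chain (bond O1–C8a), so that Me3SiF is the only by-product. The closest known reaction types are the siloxydiene aldol–cyclisation (formal hetero-Diels–Alder) route to 2,3-dihydro-4-pyranones, in which the aryl C–F bond here plays the part of the vinylogous alkoxy leaving group, and the fluoride-catalysed SNAr etherification of aryl fluorides by silyl ethers; their merger into one flavanone-forming operation is the untested part. Ring C closes by intramolecular addition–elimination at an aromatic carbon, a 6-endo-trig oxa-Michael attack on the C4=O/C4a=C8a vinylogous acyl fluoride (6-exo-trig if counted against the C8a=C8 bond) followed by loss of fluoride. The C2 stereocentre is set by the oxazaborolidinone in the aldol event (reagent control over the aldehyde face) and is carried into 14 unchanged because the C2–O bond is never broken. The step needs ring closure to outrun retro-aldol cleavage of 13, which the ortho C4 ketone activating C8a–F, the meta (not ortho or para) placement of both OMOM groups relative to fluorine and the six-membered transition state should secure, and it needs O1 to bond to C8a and not to C5, which is certain because only C8a carries a leaving group. Aldehyde 11 is kept in slight excess so that no enol silane remains to give a racemic fluoride-triggered aldol once the fluoride source is added.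

Step 7
Reactants: 14 (2S)-5,7-bis(methoxymethoxy)-2-[4-(methoxymethoxy)phenyl]-6-methyl-8-(3-methylbut-2-en-1-yl)-2,3-dihydro-4H-chromen-4-one
Product: 15 (2S)-5,7-dihydroxy-2-(4-hydroxyphenyl)-6-methyl-8-(3-methylbut-2-en-1-yl)-2,3-dihydro-4H-chromen-4-one (6-methyl-8-prenylnaringenin)
Conditions: HCl in MeOH (1.25 M), 40 °C
Reagents that add atoms: none
Why: Acid-catalysed acetal solvolysis (MOM cleavage) should free the three phenols under conditions mild enough to leave the prenyl alkene alone and, being free of base, to leave ring C closed, so C2 keeps its S configuration.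

Compound list
1 | 5-fluorobenzene-1,3-diol (5-fluororesorcinol) | Oc1cc(O)cc(F)c1 | starting material
2 | 1-fluoro-3,5-bis(methoxymethoxy)benzene | COCOc1cc(F)cc(OCOC)c1 | intermediate
3 | [4-fluoro-2,6-bis(methoxymethoxy)phenyl]lithium | [Li]c1c(OCOC)cc(F)cc1OCOC | intermediate
4 | 5-fluoro-1,3-bis(methoxymethoxy)-2-methylbenzene | Cc1c(OCOC)cc(F)cc1OCOC | intermediate
5 | [6-fluoro-2,4-bis(methoxymethoxy)-3-methylphenyl]lithium | [Li]c1c(F)cc(OCOC)c(C)c1OCOC | intermediate
6 | 1-fluoro-3,5-bis(methoxymethoxy)-4-methyl-2-(3-methylbut-2-en-1-yl)benzene | CC(C)=CCc1c(F)cc(OCOC)c(C)c1OCOC | intermediate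
7 | [2-fluoro-4,6-bis(methoxymethoxy)-5-methyl-3-(3-methylbut-2-en-1-yl)phenyl]lithium | [Li]c1c(F)c(CC=C(C)C)c(OCOC)c(C)c1OCOC | intermediate
8 | 1-[2-fluoro-4,6-bis(methoxymethoxy)-5-methyl-3-(3-methylbut-2-en-1-yl)phenyl]ethan-1-one | CC(=O)c1c(F)c(CC=C(C)C)c(OCOC)c(C)c1OCOC | intermediate
9 | lithium 1-[2-fluoro-4,6-bis(methoxymethoxy)-5-methyl-3-(3-methylbut-2-en-1-yl)phenyl]ethen-1-olate | C=C(O[Li])c1c(F)c(CC=C(C)C)c(OCOC)c(C)c1OCOC | intermediate
10 | {1-[2-fluoro-4,6-bis(methoxymethoxy)-5-methyl-3-(3-methylbut-2-en-1-yl)phenyl]ethenyloxy}trimethylsilane | C=C(O[Si](C)(C)C)c1c(F)c(CC=C(C)C)c(OCOC)c(C)c1OCOC | intermediate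
11 | 4-(methoxymethoxy)benzaldehyde | COCOc1ccc(C=O)cc1 | starting material
12 | (3S)-1-[2-fluoro-4,6-bis(methoxymethoxy)-5-methyl-3-(3-methylbut-2-en-1-yl)phenyl]-3-[4-(methoxymethoxy)phenyl]-3-(trimethylsilyloxy)propan-1-one | C[Si](C)(C)O[C@H](c1ccc(OCOC)cc1)CC(=O)c1c(F)c(CC=C(C)C)c(OCOC)c(C)c1OCOC | intermediate
13 | tetrabutylammonium (1S)-3-[2-fluoro-4,6-bis(methoxymethoxy)-5-methyl-3-(3-methylbut-2-en-1-yl)phenyl]-1-[4-(methoxymethoxy)phenyl]-3-oxopropan-1-olate | CCCC[N+](CCCC)(CCCC)CCCC.[O-][C@H](c1ccc(OCOC)cc1)CC(=O)c1c(F)c(CC=C(C)C)c(OCOC)c(C)c1OCOC | intermediate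
14 | (2S)-5,7-bis(methoxymethoxy)-2-[4-(methoxymethoxy)phenyl]-6-methyl-8-(3-methylbut-2-en-1-yl)-2,3-dihydro-4H-chromen-4-one | CC(C)=CCc1c(OCOC)c(C)c(OCOC)c2c1O[C@H](c1ccc(OCOC)cc1)CC2=O | intermediate
15 | (2S)-5,7-dihydroxy-2-(4-hydroxyphenyl)-6-methyl-8-(3-methylbut-2-en-1-yl)-2,3-dihydro-4H-chromen-4-one (6-methyl-8-prenylnaringenin) | CC(C)=CCc1c(O)c(C)c(O)c2c1O[C@H](c1ccc(O)cc1)CC2=O | target

Total step count: 7
Longest linear sequence: 7 steps (1 → 15)

Steps most likely to fail

Step 6 (Proposed new method). What may go wrong: retro-aldol cleavage of the alkoxide competing with ring closure (loss of material and of enantiopurity), capture of the fluoride by the boron catalyst so that the relay stalls, or base-induced opening of ring C after closure. The fallback uses known chemistry and makes the C2–aryl bond last. It sets out from ketone 8: Claisen formylation with ethyl formate and NaH in THF should give 3-[2-fluoro-4,6-bis(methoxymethoxy)-5-methyl-3-(3-methylbut-2-en-1-yl)phenyl]-3-oxopropanal F1. Its enolate oxygen should displace the ortho fluorine on warming with K2CO3 in DMF (80 °C) to give 5,7-bis(methoxymethoxy)-6-methyl-8-(3-methylbut-2-en-1-yl)-4H-chromen-4-one F2. Asymmetric 1,4-addition of 4-(methoxymethoxy)phenylboronic acid ([RhCl(C2H4)2]2, chiral diene ligand of the enantiomeric series that gives the 2S product, aq. KOH, dioxane) then comes back to the route at 14.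

Step 2. What may go wrong: metalation at a fluorine-flanked position in competition with the position between the OMOM groups, leading to the regioisomeric methyl compound or, through loss of LiF, to aryne-derived material. The fallback sets out from 2 and blocks the fluorine-flanked positions first: double deprotonation–silylation with in situ trapping (LiN(i-Pr)2, Me3SiCl, THF, −78 °C) should give [2-fluoro-4,6-bis(methoxymethoxy)-1,3-phenylene]bis(trimethylsilane) F3. Its only remaining C–H lies between the OMOM groups and is lithiated and methylated (n-BuLi, THF, 0 °C; MeI) to [2-fluoro-4,6-bis(methoxymethoxy)-5-methyl-1,3-phenylene]bis(trimethylsilane) F4. Protodesilylation with Bu4NF in wet THF comes back to the route at 4.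

Step 3. What may go wrong: SN2′ attack at the tertiary terminus of the prenyl electrophile (reverse prenylation), or loss of LiF from aryllithium 5 if the alkylation needs warming. The fallback sets out from 4: the same lithiation is trapped at −78 °C with allyl bromide, where both termini are identical, to give 1-fluoro-3,5-bis(methoxymethoxy)-4-methyl-2-(prop-2-en-1-yl)benzene F5. Olefin cross-metathesis with 2-methyl-2-butene (second-generation Grubbs catalyst, RuCl2(=CHPh)(H2IMes)(PCy3), CH2Cl2, 40 °C) comes back to the route at 6.

Further compounds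
F1 | step 6 | 3-[2-fluoro-4,6-bis(methoxymethoxy)-5-methyl-3-(3-methylbut-2-en-1-yl)phenyl]-3-oxopropanal | O=CCC(=O)c1c(F)c(CC=C(C)C)c(OCOC)c(C)c1OCOC
F2 | step 6 | 5,7-bis(methoxymethoxy)-6-methyl-8-(3-methylbut-2-en-1-yl)-4H-chromen-4-one | CC(C)=CCc1c(OCOC)c(C)c(OCOC)c2c1OC=CC2=O
F3 | step 2 | [2-fluoro-4,6-bis(methoxymethoxy)-1,3-phenylene]bis(trimethylsilane) | C[Si](C)(C)c1c(F)c([Si](C)(C)C)c(OCOC)cc1OCOC
F4 | step 2 | [2-fluoro-4,6-bis(methoxymethoxy)-5-methyl-1,3-phenylene]bis(trimethylsilane) | C[Si](C)(C)c1c(F)c([Si](C)(C)C)c(OCOC)c(C)c1OCOC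
F5 | step 3 | 1-fluoro-3,5-bis(methoxymethoxy)-4-methyl-2-(prop-2-en-1-yl)benzene | C=CCc1c(F)cc(OCOC)c(C)c1OCOC
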